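**Retrosynthetic overview**

- The target (2R,3R) is reached from the 3-acetoxyflavan 14 by raising C4 from CH2 to C=O (DDQ/water, then oxidation) and hydrogenolysis of three benzyl ethers.
- The route rests on the trans C2-aryl/C3-acetoxy pair of ring C. Cutting O1–C2 and C3–C4 gives a ring A ortho-quinone methide (C4, C4a, C8a, O1) and the C2–C3 unit as (E)-2-(4-benzyloxyphenyl)vinyl acetate 12. One oxa-(4+2) addition then forms ring C and both stereocentres with the acetate already on C3.
- The methide comes from salicyl alcohol 8, made from methyl 4-O-methylgallate 1 by benzylation, reduction, oxidation, Baeyer–Villiger oxidation, ortho-formylation and reduction.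
- The enol acetate is made as the pure E isomer from alkyne 9 by hydroboration, conversion into the trifluoroborate and copper-catalysed C–O coupling with acetic acid. Enol acetylation of the arylacetaldehyde would give E/Z mixtures, and the alkene geometry sets the 2,3-trans relationship.
- Rings A and B are bought as arenes; ring C is the only ring formed (step 10).

Key step: step 10

Assumption: the sense of induction of the chiral phosphoric acid in step 10 cannot be predicted with confidence; the catalyst enantiomer that furnishes the (2R,3S) flavan is to be used.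

**Route**

Step 1
Reactants: 1 methyl 3,5-dihydroxy-4-methoxybenzoate
Product: 2 methyl 3,5-bis(benzyloxy)-4-methoxybenzoate
Conditions: BnBr, K2CO3, DMF, 60 °C
Reagents that add atoms: benzyl bromide BrCc1ccccc1
Why: Williamson etherification alkylates both phenols under carbonate base while the methyl ester is untouched.

Step 2
Reactants: 2 methyl 3,5-bis(benzyloxy)-4-methoxybenzoate
Product: 3 [3,5-bis(benzyloxy)-4-methoxyphenyl]methanol
Conditions: LiAlH4, THF, 0 °C to rt
Reagents that add atoms: none
Why: Hydride reduction of the ester with LiAlH4 gives the primary benzylic alcohol; aryl benzyl and methyl ethers are inert.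

Step 3
Reactants: 3 [3,5-bis(benzyloxy)-4-methoxyphenyl]methanol
Product: 4 3,5-bis(benzyloxy)-4-methoxybenzaldehyde
Conditions: MnO2, CH2Cl2, rt
Reagents that add atoms: none
Why: Oxidation of a benzylic alcohol by MnO2 stops cleanly at the aldehyde.

Step 4
Reactants: 4 3,5-bis(benzyloxy)-4-methoxybenzaldehyde
Product: 6 3,5-bis(benzyloxy)-4-methoxyphenol, via aryl formate 5 (not isolated)
Conditions: mCPBA, CH2Cl2, rt; then K2CO3 (cat.), MeOH, rt
Reagents that add atoms: mCPBA O=C(OO)c1cccc(Cl)c1
Why: Baeyer–Villiger (Dakin-type) oxidation, in which the electron-rich aryl group migrates in the Criegee intermediate to give aryl formate 5, which mild methanolysis cleaves to the phenol.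

Step 5
Reactants: 6 3,5-bis(benzyloxy)-4-methoxyphenol
Product: 7 4,6-bis(benzyloxy)-2-hydroxy-5-methoxybenzaldehyde
Conditions: MgCl2, Et3N, (CH2O)n, MeCN, reflux
Reagents that add atoms: paraformaldehyde (as formaldehyde) C=O
Why: Magnesium-phenoxide-directed ortho-formylation (Casnati–Skattebøl) delivers formaldehyde next to the phenoxide and a second formaldehyde oxidises the hydroxymethyl group by hydride transfer; the two ortho positions of 6 are equivalent and the para position is blocked, so one product is possible.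

Step 6
Reactants: 7 4,6-bis(benzyloxy)-2-hydroxy-5-methoxybenzaldehyde
Product: 8 3,5-bis(benzyloxy)-2-(hydroxymethyl)-4-methoxyphenol
Conditions: NaBH4, THF/MeOH, 0 °C; neutral work-up, used promptly
Reagents that add atoms: none
Why: Borohydride reduction of the aldehyde gives the benzylic alcohol, and the neutral work-up keeps the acid-labile salicyl alcohol intact.

Step 7
Reactants: 9 1-(benzyloxy)-4-ethynylbenzene
Product: 10 2-[(E)-2-(4-benzyloxyphenyl)vinyl]-4,4,5,5-tetramethyl-1,3,2-dioxaborolane
Conditions: pinacolborane, Cp2Zr(H)Cl (5 mol%), Et3N (10 mol%), neat, 60 °C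
Reagents that add atoms: pinacolborane CC1(C)OBOC1(C)C
Why: Zirconium-hydride-catalysed syn hydroboration of the terminal alkyne places boron on the terminal carbon and should give only the E alkenylboronate.

Step 8
Reactants: 10 2-[(E)-2-(4-benzyloxyphenyl)vinyl]-4,4,5,5-tetramethyl-1,3,2-dioxaborolane
Product: 11 potassium (E)-[2-(4-benzyloxyphenyl)vinyl]trifluoroborate
Conditions: KHF2, MeOH/H2O, rt
Reagents that add atoms: potassium hydrogen difluoride [K+].[F-].F
Why: Fluoride exchange on boron with KHF2 turns the pinacol ester into the crystalline trifluoroborate without touching the alkene geometry.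

Step 9
Reactants: 11 potassium (E)-[2-(4-benzyloxyphenyl)vinyl]trifluoroborate
Product: 12 (E)-2-(4-benzyloxyphenyl)vinyl acetate
Conditions: AcOH, CuBr (10 mol%), DMAP (20 mol%), 4 Å MS, O2 (1 atm), MeCN, 60 °C
Reagents that add atoms: acetic acid CC(=O)O
Why: Chan–Lam-type copper-catalysed oxidative C–O coupling of an alkenyltrifluoroborate with a carboxylic acid, in which transmetalation to copper and reductive elimination both go with retention, so the E geometry is carried into the enol ester.

Step 10
Reactants: 8 3,5-bis(benzyloxy)-2-(hydroxymethyl)-4-methoxyphenol; 12 (E)-2-(4-benzyloxyphenyl)vinyl acetate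
Product: 14 (2R,3S)-5,7-bis(benzyloxy)-2-(4-benzyloxyphenyl)-6-methoxychroman-3-yl acetate, via ortho-quinone methide 13 (not isolated)
Conditions: 3,3'-bis(2,4,6-triisopropylphenyl)-1,1'-binaphthyl-2,2'-diyl hydrogen phosphate (10 mol%, enantiomer chosen for (2R,3S)-14), 4 Å MS, toluene, −20 °C, slow addition of 8 to 12 (2 equiv)
Reagents that add atoms: none
Why: Proposed new method: the phosphoric acid ionises the benzylic alcohol of 8, which is activated by the ortho-hydroxyl, ortho-benzyloxy and para-benzyloxy groups, to the ortho-quinone methide 13 held as a hydrogen-bonded ion pair with the chiral phosphate; the acetoxy-bearing alkene carbon (C3) then bonds to the methide carbon C4 while positive charge builds at C2, and O1 closes onto C2 in a concerted, asynchronous inverse-demand oxa-(4+2) addition. The closest known reaction type is the chiral phosphoric acid or N-triflylphosphoramide catalysed hetero-Diels–Alder reaction of ortho-quinone methides, made in the flask from ortho-hydroxybenzyl alcohols, with styrenes and enol ethers; an enol ester as the 2π partner and a methide carbon without a substituent are not covered by it. Ring C closes as a six-membered ring by this (4+2) cycloaddition, with C3–C4 formed ahead of O1–C2. The trans relationship of C2 and C3 follows from suprafacial addition across the E double bond (a stepwise path through the 4-benzyloxybenzyl cation would also close to the diequatorial trans product), and the absolute configuration of both centres comes from the chiral phosphate, whose pocket must choose between the two mirror-image approaches of the alkene to the methide. The step needs regioselectivity (aryl at C2, acetate at C3), secured by the 4-benzyloxyphenyl group, which stabilises charge at C2 far better than the acetoxy group could at C3, and chemoselectivity against self-alkylation of 8 at its free C8 position, secured by slow addition of 8 to excess 12 and by sieves that take up the water.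

Step 11
Reactants: 14 (2R,3S)-5,7-bis(benzyloxy)-2-(4-benzyloxyphenyl)-6-methoxychroman-3-yl acetate
Product: 15 (2R,3S,4RS)-5,7-bis(benzyloxy)-2-(4-benzyloxyphenyl)-4-hydroxy-6-methoxychroman-3-yl acetate (C4 epimer mixture)
Conditions: DDQ, CH2Cl2/H2O (20:1), 0 °C to rt
Reagents that add atoms: water O
Why: Benzylic C–H oxidation by DDQ, in which hydride abstraction at C4 (flanked by the ortho and para oxygen donors of ring A) gives a stabilised cation that water captures, as is known for O-benzylated flavan-3-ol derivatives; the new C4 centre is removed in the next step and C2 and C3 are untouched.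

Step 12
Reactants: 15 (2R,3S,4RS)-5,7-bis(benzyloxy)-2-(4-benzyloxyphenyl)-4-hydroxy-6-methoxychroman-3-yl acetate
Product: 16 (2R,3R)-5,7-bis(benzyloxy)-2-(4-benzyloxyphenyl)-6-methoxy-4-oxochroman-3-yl acetate
Conditions: Dess–Martin periodinane, CH2Cl2, 0 °C to rt
Reagents that add atoms: none
Why: Dess–Martin oxidation of the secondary benzylic alcohol gives the aryl ketone under non-basic conditions that do not enolise C3; the C3 descriptor changes from S to R only because C4 now outranks C2.

Step 13
Reactants: 16 (2R,3R)-5,7-bis(benzyloxy)-2-(4-benzyloxyphenyl)-6-methoxy-4-oxochroman-3-yl acetate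
Product: 17 (2R,3R)-5,7-dihydroxy-2-(4-hydroxyphenyl)-6-methoxy-4-oxochroman-3-yl acetate (6-methoxyaromadendrin 3-O-acetate)
Conditions: H2 (1 atm), 10% Pd/C, EtOAc/THF, rt
Reagents that add atoms: none
Why: Catalytic hydrogenolysis over Pd/C under neutral conditions cleaves the three aryl benzyl ethers and should leave the acetate, the vinylogous-ester-like ketone and the C2–O1 bond in place.

**Compound list**

1 | methyl 3,5-dihydroxy-4-methoxybenzoate | COC(=O)c1cc(O)c(OC)c(O)c1 | starting material
2 | methyl 3,5-bis(benzyloxy)-4-methoxybenzoate | COC(=O)c1cc(OCc2ccccc2)c(OC)c(OCc2ccccc2)c1 | intermediate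
3 | [3,5-bis(benzyloxy)-4-methoxyphenyl]methanol | OCc1cc(OCc2ccccc2)c(OC)c(OCc2ccccc2)c1 | intermediate
4 | 3,5-bis(benzyloxy)-4-methoxybenzaldehyde | O=Cc1cc(OCc2ccccc2)c(OC)c(OCc2ccccc2)c1 | intermediate
5 | 3,5-bis(benzyloxy)-4-methoxyphenyl formate (not isolated) | O=COc1cc(OCc2ccccc2)c(OC)c(OCc2ccccc2)c1 | intermediate
6 | 3,5-bis(benzyloxy)-4-methoxyphenol | Oc1cc(OCc2ccccc2)c(OC)c(OCc2ccccc2)c1 | intermediate
7 | 4,6-bis(benzyloxy)-2-hydroxy-5-methoxybenzaldehyde | O=Cc1c(O)cc(OCc2ccccc2)c(OC)c1OCc1ccccc1 | intermediate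
8 | 3,5-bis(benzyloxy)-2-(hydroxymethyl)-4-methoxyphenol | OCc1c(O)cc(OCc2ccccc2)c(OC)c1OCc1ccccc1 | intermediate
9 | 1-(benzyloxy)-4-ethynylbenzene | C#Cc1ccc(OCc2ccccc2)cc1 | starting material
10 | 2-[(E)-2-(4-benzyloxyphenyl)vinyl]-4,4,5,5-tetramethyl-1,3,2-dioxaborolane | CC1(C)OB(/C=C/c2ccc(OCc3ccccc3)cc2)OC1(C)C | intermediate
11 | potassium (E)-[2-(4-benzyloxyphenyl)vinyl]trifluoroborate | [K+].F[B-](F)(F)/C=C/c1ccc(OCc2ccccc2)cc1 | intermediate
12 | (E)-2-(4-benzyloxyphenyl)vinyl acetate | CC(=O)O/C=C/c1ccc(OCc2ccccc2)cc1 | intermediate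
13 | 3,5-bis(benzyloxy)-4-methoxy-6-methylidenecyclohexa-2,4-dien-1-one (ortho-quinone methide, not isolated) | C=C1C(=O)C=C(OCc2ccccc2)C(OC)=C1OCc1ccccc1 | intermediate
14 | (2R,3S)-5,7-bis(benzyloxy)-2-(4-benzyloxyphenyl)-6-methoxychroman-3-yl acetate (2,3-trans) | COc1c(OCc2ccccc2)cc2c(c1OCc1ccccc1)C[C@H](OC(C)=O)[C@@H](c1ccc(OCc3ccccc3)cc1)O2 | intermediate
15 | (2R,3S,4RS)-5,7-bis(benzyloxy)-2-(4-benzyloxyphenyl)-4-hydroxy-6-methoxychroman-3-yl acetate (C4 epimer mixture, C4 left undefined) | COc1c(OCc2ccccc2)cc2c(c1OCc1ccccc1)C(O)[C@H](OC(C)=O)[C@@H](c1ccc(OCc3ccccc3)cc1)O2 | intermediate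
16 | (2R,3R)-5,7-bis(benzyloxy)-2-(4-benzyloxyphenyl)-6-methoxy-4-oxochroman-3-yl acetate | COc1c(OCc2ccccc2)cc2c(c1OCc1ccccc1)C(=O)[C@H](OC(C)=O)[C@@H](c1ccc(OCc3ccccc3)cc1)O2 | intermediate
17 | (2R,3R)-5,7-dihydroxy-2-(4-hydroxyphenyl)-6-methoxy-4-oxochroman-3-yl acetate (6-methoxyaromadendrin 3-O-acetate) | COc1c(O)cc2c(c1O)C(=O)[C@H](OC(C)=O)[C@@H](c1ccc(O)cc1)O2 | target

**Step count**

Total steps: 13. Longest linear sequence: 10 (steps 1–6, then 10–13); the ring B branch (steps 7–9) joins at step 10.

**Steps most likely to fail**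

1. Step 10 (proposed new method). The methide may be consumed by alkylating the electron-rich ring of a second molecule of 8. The alkene may add with reversed regiochemistry. The phosphate may discriminate poorly between the two mirror-image approaches, because the methide carbon carries no substituent. Fallback (known chalcone epoxide chemistry), setting out from phenol 6 and returning at ketone 16:
   - Boron-chelated ortho-acetylation of 6 (Ac2O, BF3·OEt2, rt) should give 1-[4,6-bis(benzyloxy)-2-hydroxy-5-methoxyphenyl]ethanone F1.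
   - Claisen–Schmidt condensation with commercial 4-benzyloxybenzaldehyde (KOH, EtOH) should give (E)-1-[4,6-bis(benzyloxy)-2-hydroxy-5-methoxyphenyl]-3-(4-benzyloxyphenyl)prop-2-en-1-one F2.
   - Protection of the chelated phenol (MOMCl, NaH, DMF) should give (E)-1-[4,6-bis(benzyloxy)-5-methoxy-2-(methoxymethoxy)phenyl]-3-(4-benzyloxyphenyl)prop-2-en-1-one F3.
   - Juliá–Colonna epoxidation (poly-L-leucine, urea–H2O2, DBU, THF) should give [4,6-bis(benzyloxy)-5-methoxy-2-(methoxymethoxy)phenyl][(2R,3S)-3-(4-benzyloxyphenyl)oxiran-2-yl]methanone F4.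
   - HCl in MeOH at 50 °C removes the methoxymethyl group, and the freed phenol opens the epoxide at the benzylic carbon with inversion. This should give (2R,3R)-5,7-bis(benzyloxy)-2-(4-benzyloxyphenyl)-3-hydroxy-6-methoxychroman-4-one F5.
   - Acetylation (Ac2O, pyridine) gives 16. This path bypasses steps 10–12.

2. Step 11. The C3 acetate may participate at the C4 cation, leading to acyl migration onto O4 or orthoester by-products, and the product may be over-oxidised. Fallback, setting out from flavan 14 and returning at ketone 16, with the participating ester replaced by a silyl ether: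
   - Methanolysis (K2CO3, MeOH/THF) should give (2R,3S)-5,7-bis(benzyloxy)-2-(4-benzyloxyphenyl)-6-methoxychroman-3-ol F6.
   - Silylation (TBSOTf, 2,6-lutidine, CH2Cl2) should give (2R,3S)-5,7-bis(benzyloxy)-2-(4-benzyloxyphenyl)-3-(tert-butyldimethylsilyloxy)-6-methoxychromane F7.
   - DDQ in wet CH2Cl2 should give (2R,3S,4RS)-5,7-bis(benzyloxy)-2-(4-benzyloxyphenyl)-3-(tert-butyldimethylsilyloxy)-6-methoxychroman-4-ol F8.
   - Dess–Martin oxidation should give (2R,3R)-5,7-bis(benzyloxy)-2-(4-benzyloxyphenyl)-3-(tert-butyldimethylsilyloxy)-6-methoxychroman-4-one F9.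
   - HF·pyridine in THF frees the dihydroflavonol (2R,3R)-5,7-bis(benzyloxy)-2-(4-benzyloxyphenyl)-3-hydroxy-6-methoxychroman-4-one F5 (the same compound as in the first fallback), and Ac2O/pyridine gives 16.

3. Step 9. Protodeboronation or oxidative homocoupling of the alkenylboron species may outrun C–O bond formation, and the electron-rich enol ester may hydrolyse on work-up. Fallback, setting out from alkenylboronate 10 and returning at enol acetate 12:
   - Oxidation with NaBO3·4H2O in THF/H2O should give 2-(4-benzyloxyphenyl)acetaldehyde F10.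
   - Enol acetylation (Ac2O, KOAc, 120 °C) gives the enol acetate as an E/Z mixture. The E isomer 12 is separated by crystallisation or chromatography on AgNO3-impregnated silica.

**Further compounds**

F1 | step 10 | 1-[4,6-bis(benzyloxy)-2-hydroxy-5-methoxyphenyl]ethanone | CC(=O)c1c(O)cc(OCc2ccccc2)c(OC)c1OCc1ccccc1
F2 | step 10 | (E)-1-[4,6-bis(benzyloxy)-2-hydroxy-5-methoxyphenyl]-3-(4-benzyloxyphenyl)prop-2-en-1-one | O=C(/C=C/c1ccc(OCc2ccccc2)cc1)c1c(O)cc(OCc2ccccc2)c(OC)c1OCc1ccccc1
F3 | step 10 | (E)-1-[4,6-bis(benzyloxy)-5-methoxy-2-(methoxymethoxy)phenyl]-3-(4-benzyloxyphenyl)prop-2-en-1-one | O=C(/C=C/c1ccc(OCc2ccccc2)cc1)c1c(OCOC)cc(OCc2ccccc2)c(OC)c1OCc1ccccc1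
F4 | step 10 | [4,6-bis(benzyloxy)-5-methoxy-2-(methoxymethoxy)phenyl][(2R,3S)-3-(4-benzyloxyphenyl)oxiran-2-yl]methanone | O=C([C@@H]1O[C@H]1c1ccc(OCc2ccccc2)cc1)c1c(OCOC)cc(OCc2ccccc2)c(OC)c1OCc1ccccc1
F5 | step 10 | (2R,3R)-5,7-bis(benzyloxy)-2-(4-benzyloxyphenyl)-3-hydroxy-6-methoxychroman-4-one | COc1c(OCc2ccccc2)cc2c(c1OCc1ccccc1)C(=O)[C@H](O)[C@@H](c1ccc(OCc3ccccc3)cc1)O2
F6 | step 11 | (2R,3S)-5,7-bis(benzyloxy)-2-(4-benzyloxyphenyl)-6-methoxychroman-3-ol | COc1c(OCc2ccccc2)cc2c(c1OCc1ccccc1)C[C@H](O)[C@@H](c1ccc(OCc3ccccc3)cc1)O2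
F7 | step 11 | (2R,3S)-5,7-bis(benzyloxy)-2-(4-benzyloxyphenyl)-3-(tert-butyldimethylsilyloxy)-6-methoxychromane | COc1c(OCc2ccccc2)cc2c(c1OCc1ccccc1)C[C@H](O[Si](C)(C)C(C)(C)C)[C@@H](c1ccc(OCc3ccccc3)cc1)O2
F8 | step 11 | (2R,3S,4RS)-5,7-bis(benzyloxy)-2-(4-benzyloxyphenyl)-3-(tert-butyldimethylsilyloxy)-6-methoxychroman-4-ol (C4 epimer mixture) | COc1c(OCc2ccccc2)cc2c(c1OCc1ccccc1)C(O)[C@H](O[Si](C)(C)C(C)(C)C)[C@@H](c1ccc(OCc3ccccc3)cc1)O2
F9 | step 11 | (2R,3R)-5,7-bis(benzyloxy)-2-(4-benzyloxyphenyl)-3-(tert-butyldimethylsilyloxy)-6-methoxychroman-4-one | COc1c(OCc2ccccc2)cc2c(c1OCc1ccccc1)C(=O)[C@H](O[Si](C)(C)C(C)(C)C)[C@@H](c1ccc(OCc3ccccc3)cc1)O2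
F10 | step 9 | 2-(4-benzyloxyphenyl)acetaldehyde | O=CCc1ccc(OCc2ccccc2)cc1
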